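The tetrasubstituted C11=C12 alkene, shared by the cyclohexene and the butenolide, is read as the retron of a type 2 intramolecular Diels–Alder reaction. Cutting C13–C14 and C1–C15 opens the six-membered and the twelve-membered ring of the bicyclo[9.3.1] core together. The precursor is an open-chain vinyl ketone (C14=C1–C2=O). It carries a silyl-protected γ-hydroxy dienoate whose twisted C13=C12–C11=C15 diene is inert. In the key step, desilylation lets O10 lactonise onto C18. This locks the diene s-cis, and the enone tethered at C10 adds across it. Three rings form in one operation, and C1 is set from C10. The activating C2 ketone is then deleted.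

Key step: step 14

Remark (atom labels): verticillane numbering is used. In the order of the target SMILES the atoms are C20, C4, C3, C2, C1, C14, C13, C12, C11, C10, C9, C8 (methyl C19), C7, C6 (OAc), C5, then O, C18 (lactone C=O) and C15 (methyls C16, C17).

Remark (catalyst antipodes): the route requires Re-face attack in step 3 and Si-face attack in step 10. The antipodes named follow the usual sense of induction with conjugated aldehydes, and the mirror-image catalyst would be taken if a substrate answered in the opposite sense.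

Step 1
Reactants: 1 3-methylbut-2-enal
Product: 3 2-bromo-3-methylbut-2-enal, via dibromide 2 (not isolated)
Conditions: Br2, CH2Cl2, −10 °C; then Et3N, 0 °C to rt
Reagents that add atoms: bromine, BrBr
Why: Bromination–dehydrobromination, in which Br2 adds to the enal C=C and Et3N removes the acidic α-H with loss of the tertiary bromide; no stereocentre survives and the two β-methyl groups make the alkene geometry irrelevant.

Step 2
Reactants: 4 methyl 3-methylbut-2-enoate
Product: 6 tert-butyl[(1-methoxy-3-methylbuta-1,3-dien-1-yl)oxy]dimethylsilane, via lithium dienolate 5 (not isolated)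
Conditions: LDA, THF, −78 °C; then TBSCl, DMPU, −78 °C to rt
Reagents that add atoms: tert-butyldimethylsilyl chloride, CC(C)(C)[Si](C)(C)Cl
Why: Kinetic γ-deprotonation and O-silylation of the extended enolate (silyl ketene acetal formation) should give the vinylogous nucleophile, whose ketene acetal geometry is of no consequence.

Step 3
Reactants: 3 2-bromo-3-methylbut-2-enal; 6 tert-butyl[(1-methoxy-3-methylbuta-1,3-dien-1-yl)oxy]dimethylsilane
Product: 7 methyl (2E,5R)-6-bromo-5-hydroxy-3,7-dimethylocta-2,6-dienoate
Conditions: SiCl4, (R,R)-binaphthyldiamine-derived bisphosphoramide (5 mol %), CH2Cl2, −78 °C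
Reagents that add atoms: none
Why: Catalytic enantioselective vinylogous Mukaiyama aldol addition (SiCl4 activated by a chiral Lewis base), in which the dienolate attacks through its γ-carbon on the Re face of the bound aldehyde in an open transition state; this sets C10 as R and gives the E-enoate, while any Z-isomer would lactonise to a dihydropyranone and be removed on chromatography.

Step 4
Reactants: 7 methyl (2E,5R)-6-bromo-5-hydroxy-3,7-dimethylocta-2,6-dienoate
Product: 8 methyl (2E,5R)-6-bromo-5-[(tert-butyldimethylsilyl)oxy]-3,7-dimethylocta-2,6-dienoate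
Conditions: TBSOTf, 2,6-lutidine, CH2Cl2, −78 to 0 °C
Reagents that add atoms: tert-butyldimethylsilyl triflate, CC(C)(C)[Si](C)(C)OS(=O)(=O)C(F)(F)F
Why: Silyl ether formation at the hindered allylic alcohol without touching C10; the TBS group is the safety catch that keeps O10 from lactonising before step 14.

Step 5
Reactants: 8 methyl (2E,5R)-6-bromo-5-[(tert-butyldimethylsilyl)oxy]-3,7-dimethylocta-2,6-dienoate
Product: 9 (2E,5R)-6-bromo-5-[(tert-butyldimethylsilyl)oxy]-3,7-dimethylocta-2,6-dien-1-ol
Conditions: DIBAL-H (2.5 equiv), CH2Cl2, −78 °C; Rochelle salt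
Reagents that add atoms: none
Why: 1,2-Reduction of the enoate by DIBAL-H, which leaves the vinyl bromide, the silyl ether and the alkene geometry untouched.

Step 6
Reactants: 9 (2E,5R)-6-bromo-5-[(tert-butyldimethylsilyl)oxy]-3,7-dimethylocta-2,6-dien-1-ol
Product: 10 (2E,5R)-6-bromo-5-[(tert-butyldimethylsilyl)oxy]-3,7-dimethylocta-2,6-dienal
Conditions: MnO2, CH2Cl2, rt
Reagents that add atoms: none
Why: Selective MnO2 oxidation of the primary allylic alcohol to the E-enal under neutral conditions.

Step 7
Reactants: 11 methyl prop-2-ynoate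
Product: 12 methyl 2-(tributylstannyl)prop-2-enoate
Conditions: Bu3SnH, Pd(PPh3)4 (cat.), THF, 0 °C to rt
Reagents that add atoms: tributyltin hydride, CCCC[SnH](CCCC)CCCC
Why: Palladium-catalysed syn-hydrostannation, in which the polarised ynoate takes hydride at the β-carbon and tin at the α-carbon; the β-stannyl isomer is removed by chromatography.

Step 8
Reactants: 10 (2E,5R)-6-bromo-5-[(tert-butyldimethylsilyl)oxy]-3,7-dimethylocta-2,6-dienal; 12 methyl 2-(tributylstannyl)prop-2-enoate
Product: 13 methyl (4R,6E)-4-[(tert-butyldimethylsilyl)oxy]-6-methyl-2-methylidene-8-oxo-3-(propan-2-ylidene)oct-6-enoate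
Conditions: Pd2(dba)3 (5 mol %), AsPh3, CuI (cat.), LiCl, NMP, 60 °C
Reagents that add atoms: none
Why: Stille coupling with copper(I) co-catalysis forms C11–C12 and brings in C12, C13 and C18 at once; the resulting diene is twisted out of planarity and therefore does not react as a diene.

Step 9
Reactants: 14 3-chloro-2-(chloromethyl)prop-1-ene
Product: 15 tributyl[2-(chloromethyl)prop-2-en-1-yl]stannane
Conditions: Bu3SnH, LDA, THF, 0 °C; then 14 (excess), −78 °C
Reagents that add atoms: tributyltin hydride (used as Bu3SnLi), CCCC[SnH](CCCC)CCCC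
Why: SN2 displacement of one allylic chloride by tributylstannyllithium, with excess dichloride holding the reaction at monosubstitution.

Step 10
Reactants: 13 methyl (4R,6E)-4-[(tert-butyldimethylsilyl)oxy]-6-methyl-2-methylidene-8-oxo-3-(propan-2-ylidene)oct-6-enoate; 15 tributyl[2-(chloromethyl)prop-2-en-1-yl]stannane
Product: 16 methyl (4R,6E,8S)-4-[(tert-butyldimethylsilyl)oxy]-10-(chloromethyl)-8-hydroxy-6-methyl-2-methylidene-3-(propan-2-ylidene)undeca-6,10-dienoate
Conditions: (S)-BINOL (20 mol %), Ti(OiPr)4 (10 mol %), 4 Å MS, CH2Cl2, −20 °C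
Reagents that add atoms: none
Why: Keck asymmetric allylation with a bifunctional allylstannane, in which the BINOL–Ti(IV) complex binds the enal and directs SE2' attack to its Si face; this sets C6 as S independently of remote C10 and keeps the allylic chloride for the next coupling.

Step 11
Reactants: 16 methyl (4R,6E,8S)-4-[(tert-butyldimethylsilyl)oxy]-10-(chloromethyl)-8-hydroxy-6-methyl-2-methylidene-3-(propan-2-ylidene)undeca-6,10-dienoate
Product: 17 methyl (4R,6E,8S)-8-acetoxy-4-[(tert-butyldimethylsilyl)oxy]-10-(chloromethyl)-6-methyl-2-methylidene-3-(propan-2-ylidene)undeca-6,10-dienoate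
Conditions: Ac2O, pyridine, DMAP (cat.), CH2Cl2, 0 °C to rt
Reagents that add atoms: acetic anhydride, CC(=O)OC(C)=O
Why: O-Acylation of the only free hydroxyl installs the C6 acetate of the target with retention, since the C6–O bond is not broken.

Step 12
Reactants: 17 methyl (4R,6E,8S)-8-acetoxy-4-[(tert-butyldimethylsilyl)oxy]-10-(chloromethyl)-6-methyl-2-methylidene-3-(propan-2-ylidene)undeca-6,10-dienoate; 18 prop-2-enal
Product: 19 methyl (4R,6E,8S)-8-acetoxy-4-[(tert-butyldimethylsilyl)oxy]-12-hydroxy-6-methyl-2,10-dimethylidene-3-(propan-2-ylidene)tetradeca-6,13-dienoate (C12 epimers)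
Conditions: CrCl2 (4 equiv), LiI (cat.), THF, 0 °C to rt
Reagents that add atoms: none
Why: Nozaki–Hiyama allylation, in which the allylchromium(III) species adds 1,2 to acrolein and ignores esters, the allylic acetate and the hindered acrylate; the new carbinol centre (C2) is uncontrolled and is erased in step 13.

Step 13
Reactants: 19 methyl (4R,6E,8S)-8-acetoxy-4-[(tert-butyldimethylsilyl)oxy]-12-hydroxy-6-methyl-2,10-dimethylidene-3-(propan-2-ylidene)tetradeca-6,13-dienoate
Product: 20 methyl (4R,6E,8S)-8-acetoxy-4-[(tert-butyldimethylsilyl)oxy]-6-methyl-2,10-dimethylidene-12-oxo-3-(propan-2-ylidene)tetradeca-6,13-dienoate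
Conditions: Dess–Martin periodinane, NaHCO3, CH2Cl2, 0 °C to rt
Reagents that add atoms: none
Why: Buffered Dess–Martin oxidation converts both carbinol epimers into one vinyl ketone under conditions mild enough to keep the C4(20) alkene out of conjugation.

Step 14
Reactants: 20 methyl (4R,6E,8S)-8-acetoxy-4-[(tert-butyldimethylsilyl)oxy]-6-methyl-2,10-dimethylidene-12-oxo-3-(propan-2-ylidene)tetradeca-6,13-dienoate
Product: 23 (1R,6S,7E,10R)-6-acetoxy-2-oxoverticilla-4(20),7,11-trien-18,10-olide, via hydroxy ester 21 (not isolated), via diene lactone 22 (not isolated)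
Conditions: HF·pyridine, THF, 0 °C to rt; crude into PhMe (1 mM), PPTS (cat.), BHT, 110 °C
Reagents that add atoms: none
Why: HF·pyridine frees O10–H (21), which attacks the C18 methyl ester (5-exo-trig acyl substitution, loss of MeOH) to close the γ-lactone 22, and only this closure forces the C13=C12–C11=C15 diene, held near-orthogonal in 20 by the clash of the Z-methyl on C15 with C13 or C18, into the planar s-cis form, so that no cycloaddition can start before the switch. The tethered enone C14=C1–C2=O then adds in a concerted, asynchronous [4+2] cycloaddition whose closest known relatives are the type 2 intramolecular Diels–Alder reaction (tether at the 2-position of the diene, bridgehead alkene product, gem-dimethyl diene terminus tolerated) and macrocyclising Diels–Alder reactions at high dilution, and 2-acyl dienes are known to combine readily with acrylic dienophiles. The cyclohexene is closed by the two new σ bonds C13–C14 and C1–C15, the twelve-membered ring is closed by C1–C15 in the 1,3-bridged mode, and the shifted π bond becomes the C11=C12 bridgehead alkene of the butenolide. The regioselectivity that is needed is secured electronically, because the unhindered terminus C13, β to the lactone carbonyl, bonds first to the enone β-carbon C14 ("para" to C18, "ortho" to the C15 methyls), which leaves the hindered C15–C1 bond to form late between a tertiary allylic and an α-keto centre. The only new stereocentre, C1, is controlled by C10, since C9 projects from one face of the flat diene lactone and the eight-atom chain can bring the enone only to that face and only with C2=O endo under C11 rather than around the C15 methyls, which places C2 and C9 on the same face, that is 1R from 10R. Chemoselectivity rests on the vinyl ketone being the only activated and unhindered 2π partner (C4=C20 and C7=C8 are unactivated, the α-methylene lactone of a second molecule is 1,1-disubstituted), and dilution with BHT suppresses dimerisation and polymerisation.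

Step 15
Reactants: 23 (1R,6S,7E,10R)-6-acetoxy-2-oxoverticilla-4(20),7,11-trien-18,10-olide
Product: 24 C2 tosylhydrazone of 23
Conditions: TsNHNH2, EtOH, rt to 50 °C
Reagents that add atoms: p-toluenesulfonyl hydrazide, Cc1ccc(cc1)S(=O)(=O)NN
Why: Hydrazone condensation at the only ketone under near-neutral conditions; the lactone and acetate carbonyls do not condense and the tetrasubstituted butenolide alkene is no Michael acceptor.

Step 16
Reactants: 24 C2 tosylhydrazone of 23
Product: 27 (1R,6S,7E,10R)-6-acetoxyverticilla-4(20),7,11-trien-18,10-olide (CNP0289913.1), via N-boryl tosylhydrazine 25 (not isolated), via alkyl diazene 26 (not isolated)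
Conditions: catecholborane, CHCl3, −10 °C; then NaOAc·3H2O, reflux
Reagents that add atoms: none
Why: Caglioti-type tosylhydrazone reduction, in which the borane delivers hydride to C=N, acetate expels sulfinate from 25, and diazene 26 loses N2 to leave C2H2; since the diazene is homoallylic and not allylic, no alkene shifts, and the lactone, the acetate and C1 are not touched.

Compound list
1 | 3-methylbut-2-enal | CC(C)=CC=O | starting material
2 | 2,3-dibromo-3-methylbutanal (racemic) | CC(C)(Br)C(Br)C=O | intermediate
3 | 2-bromo-3-methylbut-2-enal | CC(C)=C(Br)C=O | intermediate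
4 | methyl 3-methylbut-2-enoate | CC(C)=CC(=O)OC | starting material
5 | lithium 1-methoxy-3-methylbuta-1,3-dien-1-olate | C=C(C)C=C(OC)[O-].[Li+] | intermediate
6 | tert-butyl[(1-methoxy-3-methylbuta-1,3-dien-1-yl)oxy]dimethylsilane (ketene acetal geometry undefined) | C=C(C)C=C(OC)O[Si](C)(C)C(C)(C)C | intermediate
7 | methyl (2E,5R)-6-bromo-5-hydroxy-3,7-dimethylocta-2,6-dienoate | COC(=O)/C=C(C)/C[C@@H](O)C(Br)=C(C)C | intermediate
8 | methyl (2E,5R)-6-bromo-5-[(tert-butyldimethylsilyl)oxy]-3,7-dimethylocta-2,6-dienoate | COC(=O)/C=C(C)/C[C@@H](O[Si](C)(C)C(C)(C)C)C(Br)=C(C)C | intermediate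
9 | (2E,5R)-6-bromo-5-[(tert-butyldimethylsilyl)oxy]-3,7-dimethylocta-2,6-dien-1-ol | OC/C=C(C)/C[C@@H](O[Si](C)(C)C(C)(C)C)C(Br)=C(C)C | intermediate
10 | (2E,5R)-6-bromo-5-[(tert-butyldimethylsilyl)oxy]-3,7-dimethylocta-2,6-dienal | O=C/C=C(C)/C[C@@H](O[Si](C)(C)C(C)(C)C)C(Br)=C(C)C | intermediate
11 | methyl prop-2-ynoate | C#CC(=O)OC | starting material
12 | methyl 2-(tributylstannyl)prop-2-enoate | C=C(C(=O)OC)[Sn](CCCC)(CCCC)CCCC | intermediate
13 | methyl (4R,6E)-4-[(tert-butyldimethylsilyl)oxy]-6-methyl-2-methylidene-8-oxo-3-(propan-2-ylidene)oct-6-enoate | O=C/C=C(C)/C[C@@H](O[Si](C)(C)C(C)(C)C)C(=C(C)C)C(=C)C(=O)OC | intermediate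
14 | 3-chloro-2-(chloromethyl)prop-1-ene | ClCC(=C)CCl | starting material
15 | tributyl[2-(chloromethyl)prop-2-en-1-yl]stannane | C=C(CCl)C[Sn](CCCC)(CCCC)CCCC | intermediate
16 | methyl (4R,6E,8S)-4-[(tert-butyldimethylsilyl)oxy]-10-(chloromethyl)-8-hydroxy-6-methyl-2-methylidene-3-(propan-2-ylidene)undeca-6,10-dienoate | ClCC(=C)C[C@H](O)/C=C(C)/C[C@@H](O[Si](C)(C)C(C)(C)C)C(=C(C)C)C(=C)C(=O)OC | intermediate
17 | methyl (4R,6E,8S)-8-acetoxy-4-[(tert-butyldimethylsilyl)oxy]-10-(chloromethyl)-6-methyl-2-methylidene-3-(propan-2-ylidene)undeca-6,10-dienoate | ClCC(=C)C[C@H](OC(C)=O)/C=C(C)/C[C@@H](O[Si](C)(C)C(C)(C)C)C(=C(C)C)C(=C)C(=O)OC | intermediate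
18 | prop-2-enal (acrolein) | C=CC=O | starting material
19 | methyl (4R,6E,8S)-8-acetoxy-4-[(tert-butyldimethylsilyl)oxy]-12-hydroxy-6-methyl-2,10-dimethylidene-3-(propan-2-ylidene)tetradeca-6,13-dienoate (C12 epimers) | C=CC(O)CC(=C)C[C@H](OC(C)=O)/C=C(C)/C[C@@H](O[Si](C)(C)C(C)(C)C)C(=C(C)C)C(=C)C(=O)OC | intermediate
20 | methyl (4R,6E,8S)-8-acetoxy-4-[(tert-butyldimethylsilyl)oxy]-6-methyl-2,10-dimethylidene-12-oxo-3-(propan-2-ylidene)tetradeca-6,13-dienoate | C=CC(=O)CC(=C)C[C@H](OC(C)=O)/C=C(C)/C[C@@H](O[Si](C)(C)C(C)(C)C)C(=C(C)C)C(=C)C(=O)OC | intermediate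
21 | methyl (4R,6E,8S)-8-acetoxy-4-hydroxy-6-methyl-2,10-dimethylidene-12-oxo-3-(propan-2-ylidene)tetradeca-6,13-dienoate | C=CC(=O)CC(=C)C[C@H](OC(C)=O)/C=C(C)/C[C@@H](O)C(=C(C)C)C(=C)C(=O)OC | intermediate
22 | (5R)-5-[(2E,4S)-4-acetoxy-2-methyl-6-methylidene-8-oxodeca-2,9-dien-1-yl]-3-methylidene-4-(propan-2-ylidene)dihydrofuran-2(3H)-one | C=CC(=O)CC(=C)C[C@H](OC(C)=O)/C=C(C)/C[C@H]1OC(=O)C(=C)C1=C(C)C | intermediate
23 | (1R,6S,7E,10R)-6-acetoxy-2-oxoverticilla-4(20),7,11-trien-18,10-olide | C=C1CC(=O)[C@@H]2CCC3=C([C@@H](C/C(C)=C/[C@@H](OC(C)=O)C1)OC3=O)C2(C)C | intermediate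
24 | C2 tosylhydrazone of 23 (C=N geometry undefined) | C=C1CC(=NNS(=O)(=O)c4ccc(C)cc4)[C@@H]2CCC3=C([C@@H](C/C(C)=C/[C@@H](OC(C)=O)C1)OC3=O)C2(C)C | intermediate
25 | C2 N-(1,3,2-benzodioxaborol-2-yl)-N'-tosylhydrazine (C2 epimers) | C=C1CC(N(B4Oc5ccccc5O4)NS(=O)(=O)c4ccc(C)cc4)[C@@H]2CCC3=C([C@@H](C/C(C)=C/[C@@H](OC(C)=O)C1)OC3=O)C2(C)C | intermediate
26 | C2 alkyl diazene (C2 epimers) | C=C1CC(N=N)[C@@H]2CCC3=C([C@@H](C/C(C)=C/[C@@H](OC(C)=O)C1)OC3=O)C2(C)C | intermediate
27 | (1R,6S,7E,10R)-6-acetoxyverticilla-4(20),7,11-trien-18,10-olide (CNP0289913.1) | C=C1CC[C@@H]2CCC3=C([C@@H](C/C(C)=C/[C@@H](OC(C)=O)C1)OC3=O)C2(C)C | target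

Total step count: 16
Longest linear sequence: 13 steps (steps 1, 3, 4, 5, 6, 8, 10, 11, 12, 13, 14, 15, 16, from 3-methylbut-2-enal)

Steps most likely to fail

Step 14. Several things may go wrong. The cycloaddition may be too slow at a useful dilution, so that oligomerisation of the diene lactone or polymerisation of the enone takes over. The tether may fold into the 1,4-bridged orientation. A 1,5-hydrogen shift of the Z-methyl group may drain the diene. The fallback separates the two carbocyclic ring closures and sets out from 17.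
- HF·pyridine and then PPTS should give the diene lactone allylic chloride F1.
- An intermolecular Diels–Alder reaction with acrolein 18 (PhMe, 80 °C) builds the cyclohexene–butenolide as the bicyclic C1 carbaldehyde F2. Its C1 epimers are separated, and the unwanted one is recycled by base equilibration of the enolisable aldehyde.
- An intramolecular Nozaki–Hiyama allylation (CrCl2, THF, high dilution) closes the twelve-membered ring at C2–C3 to the macrocyclic C2 carbinol F3.
- Dess–Martin oxidation comes back to the route at 23.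

Step 8. Transmetalation of the hindered, electron-poor α-stannyl acrylate onto the crowded vinylpalladium species may be slow. Protodestannylation and homocoupling would then consume the stannane. The fallback builds the same unit from a slim sp partner plus CO and sets out from 10.
- Sonogashira coupling with trimethylsilylacetylene (PdCl2(PPh3)2, CuI, iPr2NH) should give the silyl enyne enal F4.
- K2CO3 in MeOH gives the terminal enyne enal F5.
- A branched-selective palladium-catalysed methoxycarbonylation of the alkyne (Pd(OAc)2, 2-PyPPh2, MsOH cat., CO, MeOH) forms C12–C18 and comes back to the route at 13.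

Step 15. Condensation at the C2 ketone, flanked by the tertiary C1 and the quaternary C15, may be slow. The longer exposure or added acid may then move the C4(20) alkene into conjugation with C2. The fallback replaces the hydrazone chemistry by a radical deoxygenation and sets out from 23.
- Luche reduction (NaBH4, CeCl3, MeOH) gives the macrocyclic C2 carbinol F3.
- 1,1'-Thiocarbonyldiimidazole with DMAP gives the C2 imidazole-1-carbothioate F6.
- Barton–McCombie reduction (Bu3SnH, AIBN, PhMe, 80 °C) comes back to the route at 27.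

Further compounds
F1 | step 14 | (5R)-5-[(2E,4S)-4-acetoxy-6-(chloromethyl)-2-methylhepta-2,6-dien-1-yl]-3-methylidene-4-(propan-2-ylidene)dihydrofuran-2(3H)-one | ClCC(=C)C[C@H](OC(C)=O)/C=C(C)/C[C@H]1OC(=O)C(=C)C1=C(C)C
F2 | step 14 | (3R,5R)-3-[(2E,4S)-4-acetoxy-6-(chloromethyl)-2-methylhepta-2,6-dien-1-yl]-4,4-dimethyl-1-oxo-1,3,4,5,6,7-hexahydro-2-benzofuran-5-carbaldehyde | ClCC(=C)C[C@H](OC(C)=O)/C=C(C)/C[C@H]1OC(=O)C2=C1C(C)(C)[C@H](C=O)CC2
F3 | step 14 | (1R,6S,7E,10R)-6-acetoxy-2-hydroxyverticilla-4(20),7,11-trien-18,10-olide (C2 epimers) | C=C1CC(O)[C@@H]2CCC3=C([C@@H](C/C(C)=C/[C@@H](OC(C)=O)C1)OC3=O)C2(C)C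
F4 | step 8 | (2E,5R)-5-[(tert-butyldimethylsilyl)oxy]-3,7-dimethyl-6-[(trimethylsilyl)ethynyl]octa-2,6-dienal | O=C/C=C(C)/C[C@@H](O[Si](C)(C)C(C)(C)C)C(C#C[Si](C)(C)C)=C(C)C
F5 | step 8 | (2E,5R)-5-[(tert-butyldimethylsilyl)oxy]-6-ethynyl-3,7-dimethylocta-2,6-dienal | O=C/C=C(C)/C[C@@H](O[Si](C)(C)C(C)(C)C)C(C#C)=C(C)C
F6 | step 15 | O-[(1R,6S,7E,10R)-6-acetoxy-18-oxo-18,10-epoxyverticilla-4(20),7,11-trien-2-yl] 1H-imidazole-1-carbothioate (C2 epimers) | C=C1CC(OC(=S)n4ccnc4)[C@@H]2CCC3=C([C@@H](C/C(C)=C/[C@@H](OC(C)=O)C1)OC3=O)C2(C)C
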